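At 1.0 h, has the red flask stopped, and how is its substrate shared between target and other capture product?

| flask | substrate | first nucleophile | second nucleophile | remark | time |
|---|---|---|---|---|---|
| red | 0.50 M | 1.5 equiv | 1 equiv | the very flask that is asked about, followed so far |  |
| ochre | 0.50 M | 3 equiv | 1 equiv | run made earlier |  |
| flask | 0.50 M | 1.50 equiv | 1.00 equiv |  | 1.0 h |

- red (time / min: substrate / %, target / %, other capture product / %): 1.00: 80.8, 7.2, 11.6; 2.00: 65.1, 13.9, 21.7; 3.00: 51.4, 19.3, 30.0; 4.00: 41.2, 21.5, 36.2; 5.00: 34.0, 24.5, 42.0; 6.00: 26.7, 27.1, 47.0; 8.00: 16.9, 29.4, 53.4
- ochre (time / min: substrate / %, target / %, other capture product / %): 6.00: 26.6, 38.9, 34.8; 12.0: 7.8, 45.7, 47.7; 20.0: 1.9, 48.6, 51.4; 25.0: 0.5, 47.2, 52.4; 30.0: 0, 47.7, 53.0; 40.0: 0, 47.2, 52.7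

(standard deviation of a reading: 0.5 percentage points)

- at 1.0 h, what has stopped the reaction, if anything has (all of the substrate has reacted / it is still moving / the second nucleophile has run out first)
- how much of the substrate has reacted by 1.0 h
- how much target there is at 1.0 h, in percent of the substrate charged
- how much other capture product there is at 1.0 h, in percent of the substrate charged

- the reaction counts as stopped when no species that holds the substrate changes by six tenths of a point or more over the second half of the time

The ladder of times starts with capture. At the first red reading, substrate, target and other capture product already sum to 99.6%, within the scatter of 0.5 percentage points, so any intermediate stands too low to read. Next comes the substrate. The red readings give a rate constant of 0.225 /min, a half-life of 3.08 min. At 6.00 min, red shows 26.7% and ochre 26.6%, although ochre holds twice the first nucleophile, so loss of substrate is the rate-limiting step. The hour is far longer than that half-life and spans 5.87 powers of ten of substrate. Within these same minutes the red readings point to a loss of first nucleophile: target per other capture product in red falls from 0.621 in the first reading to a noisy 0.359 between the last two, although capture has taken less first nucleophile than second. On the last rung the products stand still: ochre reads target at 47.7% at 30.0 min and 47.2% at 40.0 min, a plateau within scatter.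

The flask therefore ends as a split, and the ochre plateau gives the quantity to carry: the ratio per equivalent, read as 0.299, an apparent selectivity factor, meaning final target over final other capture product, divided by charged first over second nucleophile, at a fixed substrate charge. Taking it as unchanged for this recipe, in logarithms, −0.524 plus 0.176 gives an estimated final ratio of 0.448. My own reckoning is thus 30.9% target and 69.1% other capture product, which leaves second nucleophile over.

The forecast, reasoning that “a slow ionisation comes first, followed by competitive capture”, says all of the substrate has reacted, with 100% conversion, 32.5% target and 67.5% other capture product, a little more target than my reckoning.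

The flask gives: all of the substrate has reacted, conversion >99.9%, target 33.0%, other capture product 67.0%.

    substrate → intermediate (k = 0.220 /min)
    second nucleophile + intermediate → other capture product (k = 39.0 /M/min)
    first nucleophile + intermediate → target (k = 17.0 /M/min)
    first nucleophile → decomposed reagent (k = 0.120 /min)

The flask's final ratio is 0.493, beside the 0.448 reckoned from ochre. Target stands this low chiefly because intermediate also goes to other capture product: the run without that path gives 89.1% target against 33.0%. For the neighbour with 2.50 equiv of second nucleophile, the ratio per equivalent gives 0.179, so 15.2% target. Computed, that flask holds 15.3% target and 84.7% other capture product.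

The earlier runs and the new flask are simulated with made-up constants; the scatter is artificial.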